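**Retrosynthetic overview**

1. Chain numbering runs from C1 (alkyne CH) to C15 (CH3). Ring A is the enol-ether ring (O–C7–C8–C9–C10) and ring B is the O–C9–C10–C11–C12 ring; ring B is built first, ring A second.
2. Last events: C8–Br by SN2 inversion of a C8 alcohol, and the 3Z enyne by Z-selective enyne cross-metathesis on a C3–C5 allyl group.
3. Key step: ring A, the 6E enol ether and the C5–C6 bond are made together by a PdCl2-catalysed anti-oxypalladation/allylation of a terminal alkynol. The usual 5-exo hydroalkoxylation of an internal alkynol would give the 6Z isomer.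
4. The alkynol comes from a ring B aldehyde (ethynyl Grignard, chelation control at C8). Ring B, C12 and C13–Br come from one biomimetic bromoetherification of an (E)-alkene syn-diol.
5. The syn-diol (C9, C10) comes from (E)-hex-3-enal by Brown γ-alkoxyallylboration.

Assumption: 3-(methoxymethoxy)prop-1-ene and vinyl bromide (as a THF solution) are bought as catalogue items.

**Route**

Step 1
Reactants: 1 (3E)-hex-3-en-1-ol
Product: 2 (3E)-hex-3-enal
Conditions: Dess–Martin periodinane, CH2Cl2, 0 °C → rt; used crude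
Reagents that add atoms: none
Why: Dess–Martin oxidation is cold and non-basic, so the β,γ-unsaturated aldehyde forms without migration of the E alkene into conjugation; no stereocentre is formed.

Step 2
Reactants: 2 (3E)-hex-3-enal; 3 3-(methoxymethoxy)prop-1-ene
Product: 6 (3S,4S,6E)-3-(methoxymethoxy)nona-1,6-dien-4-ol, via allylborane 4 (not isolated), via borinate ester 5 (not isolated)
Conditions: 3, s-BuLi, THF, −78 °C; (+)-Ipc2BOMe; BF3·OEt2; 2, −78 °C; then NaOH, H2O2, 0 °C → rt
Reagents that add atoms: none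
Why: Brown asymmetric γ-alkoxyallylboration: the (Z)-γ-alkoxyallylborane reacts through a closed chair (Zimmerman–Traxler) transition state to give the syn C9/C10 diol pattern, and the isopinocampheyl groups of (+)-Ipc2BOMe direct attack to the Re face of the aldehyde, giving the 3S,4S isomer.

Step 3
Reactants: 6 (3S,4S,6E)-3-(methoxymethoxy)nona-1,6-dien-4-ol
Product: 7 (3S,4S,6E)-nona-1,6-diene-3,4-diol
Conditions: HCl (cat.), MeOH, 50 °C
Reagents that add atoms: none
Why: Acid-catalysed acetal exchange (MOM cleavage) transfers the methoxymethyl group to methanol and touches neither the stereocentres nor the alkenes.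

Step 4
Reactants: 7 (3S,4S,6E)-nona-1,6-diene-3,4-diol
Product: 8 (2S,3S,5R)-5-[(1S)-1-bromopropyl]-2-ethenyloxolan-3-ol
Conditions: NBS, CH2Cl2, 0 °C, dark
Reagents that add atoms: N-bromosuccinimide, O=C1CCC(=O)N1Br
Why: 5-exo-trig bromoetherification (halocyclisation) of the more electron-rich E-disubstituted alkene by O9: anti addition of O and Br across the E alkene fixes the C12/C13 erythro relationship, and the faster-cyclising bromonium ion places the new side chain trans to both the vinyl group and the C10 hydroxyl (2,5-trans ring; expected dr about 4:1 with a little 6-endo product, both removed by chromatography).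

Step 5
Reactants: 8 (2S,3S,5R)-5-[(1S)-1-bromopropyl]-2-ethenyloxolan-3-ol
Product: 10 (2R,3S,5R)-5-[(1S)-1-bromopropyl]-3-hydroxyoxolane-2-carbaldehyde, via secondary ozonide 9 (not isolated)
Conditions: O3, CH2Cl2, −78 °C; then PPh3, −78 °C → rt; used crude
Reagents that add atoms: ozone, [O-][O+]=O
Why: Ozonolysis (Criegee mechanism, reductive work-up) cleaves the only remaining alkene to the C8 aldehyde without touching the stereocentres, the bromide or the alcohol.

Step 6
Reactants: 10 (2R,3S,5R)-5-[(1S)-1-bromopropyl]-3-hydroxyoxolane-2-carbaldehyde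
Product: 12 (1S)-1-[(2R,3S,5R)-5-[(1S)-1-bromopropyl]-3-hydroxyoxolan-2-yl]prop-2-yn-1-ol, via magnesium dialkoxide 11 (not isolated)
Conditions: HC≡CMgBr (3 equiv), THF, −78 → 0 °C; then aq. NH4Cl
Reagents that add atoms: ethynylmagnesium bromide, C#C[Mg]Br
Why: Grignard addition under 1,3-chelation (Cram–Reetz) and polar Felkin–Anh control, which agree: the magnesium alkoxide of the cis C10 hydroxyl ties the aldehyde into a six-membered chelate and the acetylide attacks the face away from the ring oxygen, giving the 1,2-anti/1,3-anti carbinol (expected dr about 4:1, epimer separated).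

Step 7
Reactants: 12 (1S)-1-[(2R,3S,5R)-5-[(1S)-1-bromopropyl]-3-hydroxyoxolan-2-yl]prop-2-yn-1-ol
Product: 13 (2E,3R,3aS,5R,6aS)-5-[(1S)-1-bromopropyl]-2-(but-3-en-1-ylidene)hexahydrofuro[3,2-b]furan-3-ol
Conditions: PdCl2(MeCN)2 (5 mol %), allyl chloride (10 equiv), methyloxirane (5 equiv), THF, 0 °C → rt
Reagents that add atoms: allyl chloride (3-chloroprop-1-ene), C=CCCl
Why: Utimoto-type cyclisation–allylation: divalent palladium activates the terminal alkyne, the C10 hydroxyl adds anti in a 5-exo-dig oxypalladation, and the σ-vinylpalladium inserts allyl chloride and loses chloride, so C5 is installed with retention trans to the ring oxygen (6E) while the catalyst stays divalent and methyloxirane traps the HCl.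

Step 8
Reactants: 14 ethynyltri(propan-2-yl)silane; 15 bromoethene
Product: 16 but-3-en-1-yn-1-yltri(propan-2-yl)silane
Conditions: PdCl2(PPh3)2 (2 mol %), CuI (4 mol %), i-Pr2NH, THF, 0 °C → rt
Reagents that add atoms: none
Why: Sonogashira coupling (zerovalent palladium oxidative addition to the vinyl bromide, copper acetylide transmetalation) gives the silyl 1,3-enyne; no stereocentre is formed.

Step 9
Reactants: 13 (2E,3R,3aS,5R,6aS)-5-[(1S)-1-bromopropyl]-2-(but-3-en-1-ylidene)hexahydrofuro[3,2-b]furan-3-ol; 16 but-3-en-1-yn-1-yltri(propan-2-yl)silane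
Product: 17 (2E,3R,3aS,5R,6aS)-5-[(1S)-1-bromopropyl]-2-[(3Z)-6-[tri(propan-2-yl)silyl]hex-3-en-5-yn-1-ylidene]hexahydrofuro[3,2-b]furan-3-ol
Conditions: RuCl2(=CHPh)(PCy3)(H2IMes) (second-generation Grubbs catalyst, 10 mol %), 16 (3 equiv), 1,4-benzoquinone (20 mol %), CH2Cl2, 40 °C
Reagents that add atoms: none
Why: Z-selective enyne cross-metathesis: the terminal alkene reacts with the alkynyl-substituted ruthenium alkylidene derived from 16, which favours the Z-1,3-enyne (E isomer removed by chromatography), while the hindered trisubstituted enol ether is a poor carbene acceptor and benzoquinone suppresses hydride-induced migration of the skipped diene.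

Step 10
Reactants: 17 (2E,3R,3aS,5R,6aS)-5-[(1S)-1-bromopropyl]-2-[(3Z)-6-[tri(propan-2-yl)silyl]hex-3-en-5-yn-1-ylidene]hexahydrofuro[3,2-b]furan-3-ol
Product: 18 (2E,3R,3aS,5R,6aS)-5-[(1S)-1-bromopropyl]-2-[(3Z)-hex-3-en-5-yn-1-ylidene]hexahydrofuro[3,2-b]furan-3-ol
Conditions: Bu4NF, THF, 0 °C
Reagents that add atoms: none
Why: Fluoride-mediated protodesilylation of the alkynylsilane (the proton comes from water in the reagent) leaves the secondary bromide, the enol ether and the Z alkene untouched at 0 °C, and is done before the labile allylic bromide exists.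

Step 11
Reactants: 18 (2E,3R,3aS,5R,6aS)-5-[(1S)-1-bromopropyl]-2-[(3Z)-hex-3-en-5-yn-1-ylidene]hexahydrofuro[3,2-b]furan-3-ol
Product: 19 (2E,3S,3aR,5R,6aS)-3-bromo-5-[(1S)-1-bromopropyl]-2-[(3Z)-hex-3-en-5-yn-1-ylidene]hexahydrofuro[3,2-b]furan
Conditions: CBr4, PPh3, 2,6-lutidine, CH2Cl2, −20 → 0 °C
Reagents that add atoms: carbon tetrabromide, BrC(Br)(Br)Br
Why: Appel reaction: bromide displaces the alkoxyphosphonium group by SN2 from the open convex face, inverting C8 (3R alcohol to 3S bromide, trans to O4) under neutral conditions that the enol ether, enyne and secondary bromide tolerate.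

**Compound list**

1 | (3E)-hex-3-en-1-ol | CC/C=C/CCO | starting material
2 | (3E)-hex-3-enal | CC/C=C/CC=O | intermediate
3 | 3-(methoxymethoxy)prop-1-ene (allyl methoxymethyl ether) | C=CCOCOC | starting material
4 | [(2Z)-3-(methoxymethoxy)prop-2-en-1-yl]di[(+)-isopinocampheyl]borane (formed in the flask) | COCO/C=C\CB([C@H]1C[C@H]2C[C@@H]([C@@H]1C)C2(C)C)[C@H]1C[C@H]2C[C@@H]([C@@H]1C)C2(C)C | intermediate
5 | di[(+)-isopinocampheyl]borinate ester of 6 (formed in the flask) | C=C[C@H](OCOC)[C@@H](OB([C@H]1C[C@H]2C[C@@H]([C@@H]1C)C2(C)C)[C@H]1C[C@H]2C[C@@H]([C@@H]1C)C2(C)C)C/C=C/CC | intermediate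
6 | (3S,4S,6E)-3-(methoxymethoxy)nona-1,6-dien-4-ol | C=C[C@H](OCOC)[C@@H](O)C/C=C/CC | intermediate
7 | (3S,4S,6E)-nona-1,6-diene-3,4-diol | C=C[C@H](O)[C@@H](O)C/C=C/CC | intermediate
8 | (2S,3S,5R)-5-[(1S)-1-bromopropyl]-2-ethenyloxolan-3-ol | C=C[C@@H]1O[C@@H]([C@@H](Br)CC)C[C@@H]1O | intermediate
9 | (2R,3S,5R)-5-[(1S)-1-bromopropyl]-2-(1,2,4-trioxolan-3-yl)oxolan-3-ol, secondary ozonide, both epimers at the trioxolane carbon (formed in the flask) | O1COOC1[C@@H]1O[C@@H]([C@@H](Br)CC)C[C@@H]1O | intermediate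
10 | (2R,3S,5R)-5-[(1S)-1-bromopropyl]-3-hydroxyoxolane-2-carbaldehyde | O=C[C@@H]1O[C@@H]([C@@H](Br)CC)C[C@@H]1O | intermediate
11 | bis(bromomagnesium) dialkoxide of 12 (formed in the flask) | C#C[C@H](O[Mg]Br)[C@@H]1O[C@@H]([C@@H](Br)CC)C[C@@H]1O[Mg]Br | intermediate
12 | (1S)-1-[(2R,3S,5R)-5-[(1S)-1-bromopropyl]-3-hydroxyoxolan-2-yl]prop-2-yn-1-ol | C#C[C@H](O)[C@@H]1O[C@@H]([C@@H](Br)CC)C[C@@H]1O | intermediate
13 | (2E,3R,3aS,5R,6aS)-5-[(1S)-1-bromopropyl]-2-(but-3-en-1-ylidene)hexahydrofuro[3,2-b]furan-3-ol | C=CC/C=C1/O[C@H]2C[C@H]([C@@H](Br)CC)O[C@H]2[C@H]1O | intermediate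
14 | ethynyltri(propan-2-yl)silane | C#C[Si](C(C)C)(C(C)C)C(C)C | starting material
15 | bromoethene (vinyl bromide) | C=CBr | starting material
16 | but-3-en-1-yn-1-yltri(propan-2-yl)silane | C=CC#C[Si](C(C)C)(C(C)C)C(C)C | intermediate
17 | (2E,3R,3aS,5R,6aS)-5-[(1S)-1-bromopropyl]-2-[(3Z)-6-[tri(propan-2-yl)silyl]hex-3-en-5-yn-1-ylidene]hexahydrofuro[3,2-b]furan-3-ol | CC(C)[Si](C(C)C)(C(C)C)C#C/C=C\C/C=C1/O[C@H]2C[C@H]([C@@H](Br)CC)O[C@H]2[C@H]1O | intermediate
18 | (2E,3R,3aS,5R,6aS)-5-[(1S)-1-bromopropyl]-2-[(3Z)-hex-3-en-5-yn-1-ylidene]hexahydrofuro[3,2-b]furan-3-ol | C#C/C=C\C/C=C1/O[C@H]2C[C@H]([C@@H](Br)CC)O[C@H]2[C@H]1O | intermediate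
19 | (2E,3S,3aR,5R,6aS)-3-bromo-5-[(1S)-1-bromopropyl]-2-[(3Z)-hex-3-en-5-yn-1-ylidene]hexahydrofuro[3,2-b]furan | C#C/C=C\C/C=C1/O[C@H]2C[C@H]([C@@H](Br)CC)O[C@H]2[C@@H]1Br | target

**Step count and risks**

Total step count: 11. Longest linear sequence: 10 steps (steps 1–7 and 9–11, from 1 to 19); step 8 is a one-step side branch to 16.

Steps 4 and 6 are expected to give separable diastereomer mixtures rather than to fail outright. The three steps most likely to fail are 7, 9 and 11.

Step 7 (oxypalladation–allylation cascade). The risk is protodepalladation to the 2-methylene compound or poor tolerance of the free diol. The fallback separates the two bond formations. Setting out from 12, 5-exo-dig iodoetherification with N-iodosuccinimide and NaHCO3 in MeCN at 0 °C (anti addition of O and I) gives (2E,3R,3aS,5R,6aS)-5-[(1S)-1-bromopropyl]-2-(iodomethylidene)hexahydrofuro[3,2-b]furan-3-ol F1. Stille coupling of this iodide with allyltributylstannane (Pd2(dba)3, AsPh3, CuI, DMF, rt) keeps the alkene geometry and comes back to the route at 13.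

Step 9 (enyne cross-metathesis). The risk is loss of the ruthenium carbene to the enol ether or a poor Z:E ratio. The fallback builds the enyne by cross-coupling instead of by metathesis with an enyne. Setting out from 13, silylation (Et3SiCl, imidazole, CH2Cl2) gives the O-triethylsilyl ether of 13 F2. Kinetically Z-selective cross-metathesis with (Z)-1,2-dichloroethene, using the molybdenum alkylidene Mo(NC6F5)(CHCMe2Ph)(NC4H2Me2)(OAr) (OAr = 2,6-bis(2,4,6-triisopropylphenyl)phenoxide) in benzene at rt, gives the O-triethylsilyl ether of the 2-[(3Z)-4-chlorobut-3-en-1-ylidene] analogue of 13 F3. Sonogashira coupling with 14 (Pd(PPh3)4, CuI, n-BuNH2, benzene, rt; retention of the Z geometry) gives the O-triethylsilyl ether of 17 F4. Bu4NF in THF at 0 °C removes both silyl groups, and the fallback comes back to the route at 18.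

Step 11 (Appel bromination next to the enol ether). The risk is SN2′ attack at C6, elimination or ionisation. The fallback separates activation from displacement. Setting out from 18, MsCl and Et3N in CH2Cl2 at −40 °C give the methanesulfonate of 18 F5. Displacement with LiBr in acetone at 0 °C proceeds with inversion and comes back to the route at 19.

**Further compounds**

F1 | step 7 | (2E,3R,3aS,5R,6aS)-5-[(1S)-1-bromopropyl]-2-(iodomethylidene)hexahydrofuro[3,2-b]furan-3-ol | I/C=C1/O[C@H]2C[C@H]([C@@H](Br)CC)O[C@H]2[C@H]1O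
F2 | step 9 | O-triethylsilyl ether of 13 | C=CC/C=C1/O[C@H]2C[C@H]([C@@H](Br)CC)O[C@H]2[C@H]1O[Si](CC)(CC)CC
F3 | step 9 | O-triethylsilyl ether of the 2-[(3Z)-4-chlorobut-3-en-1-ylidene] analogue of 13 | Cl/C=C\C/C=C1/O[C@H]2C[C@H]([C@@H](Br)CC)O[C@H]2[C@H]1O[Si](CC)(CC)CC
F4 | step 9 | O-triethylsilyl ether of 17 | CC(C)[Si](C(C)C)(C(C)C)C#C/C=C\C/C=C1/O[C@H]2C[C@H]([C@@H](Br)CC)O[C@H]2[C@H]1O[Si](CC)(CC)CC
F5 | step 11 | methanesulfonate of 18 | C#C/C=C\C/C=C1/O[C@H]2C[C@H]([C@@H](Br)CC)O[C@H]2[C@H]1OS(C)(=O)=O
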